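## Structural features

The target is a 2-arylbenzofuran. A benzofuran (ring A fused to the furan) carries a free hydroxyl at C6 and is joined through C2 to C1' of a pentasubstituted benzene, ring B. Ring B carries prenyl groups on C2' and C6', a methoxy group on C3', a hydroxyl on C5' and its only hydrogen on C4'. There is no stereocentre, the prenyl olefins have no E/Z element, and the biaryl axis, flanked on the benzofuran side only by O1 and C3–H, is not expected to be configurationally stable. The fragile parts are the two ortho-prenyl phenol units (acid closes them to chromans, and hydrogenation or oxidants attack them) and the electron-rich phenols and benzofuran, which oxidise in air under base. The real difficulty is ring B: four contiguous substituents, a biaryl bond buried between two ortho prenyl groups, and two meta oxygens that differ only in one methyl group. The two phenols on different rings must also be told apart, so O6 has to stay masked to the end by a group that leaves without acid, hydrogen or oxidant. The key step uses the meta-dioxygen pattern of ring B (O on C3' and C5', H on C4', carbon on C2' and C6'): it is the aldol fold of a 1,3,5-triketone whose aroyl carbonyl (the future C1') sits on benzofuran C2 and whose terminal α-methylene is the future C6'. Because C2' and C6' carry the same group, that triketone is in turn the aroylation product of a symmetric diketone.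

## Logic of the disconnections

15 to 14: the O6–allyl bond is cut. The benzofuran phenol has to be masked through two strongly basic steps and one methylation, and the allyl ether is the one common mask that tolerates all three and leaves under neutral conditions. The gain is differentiation of O6 from the ring B oxygens. The demand is a deallylation that touches neither the C-bound prenyl groups nor the free C5' phenol.

14 to 13: the O–CH3 bond on ring B is cut. In 13 the two hydroxyls are homotopic, so methylation of either gives the same 14 and no regiochemical question arises. The gain is a symmetric ring B. The demand is to stop at mono-methylation, which is a matter of stoichiometry and recycling.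

13 to 11: the C1'–C6' bond of ring B is cut (retro-aldol, through 12), which opens the ring to a linear triketone. The cut is made here because it is the only pairing of a chain carbon with a chain carbonyl that gives a six-membered carbocycle, and both prenyl positions are then fixed by the constitution of the chain. The gain is the whole of ring B with its four contiguous substituents. The demand is a carbon aldol onto a hindered, donor-substituted aroyl ketone that must outrun retro-Claisen cleavage and oxygen cyclization.

11 to 6 and 10: the bond between the aroyl carbonyl C1 and the prenyl-bearing C2 is cut. This shows that the C2 prenyl group and the C6–C10 arm are the two identical arms of one symmetric diketone, 10, and that the benzofuran arrives as a non-enolisable ester, 6. The gain is convergence: no C-prenylation of an aryl diketone and no separate acyl donor are needed. The demand is that the dianion of 10 forms at a substituted α'-methylene and is acylated on carbon.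

10 to 7 and 8: the two CH2–CH2 bonds that join the terminal carbons of 7 to the allylic CH2 of 8 are cut (through 9). Both prenyl groups of the target then come from one reagent at a stage where the regiochemistry is set by dianion reactivity. The demand is that the second deprotonation takes the remaining methyl group and not the substituted methylene.

6 to 2 and 3: the O1–C2 and C2–C3 bonds of the furan ring are cut (through 4 and 5). The ring then comes from a salicylaldehyde and a two-carbon ester by etherification and aldol condensation. The demand is complete cyclodehydration without loss of the allyl ether.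

2 to 1: the O4–allyl bond is cut. The demand is alkylation of the 4-hydroxyl only, which the hydrogen bond between the 2-hydroxyl and the aldehyde secures.

## Other disconnections considered

Alternative 1: The cut is the C3–C3a bond of the furan ring, traced back to a flavanone. The chromanone A2 would be treated with PhI(OH)OTs, a trivalent iodine electrophile, in trimethyl orthoformate. The reagent attacks the enol ether at C3, ring A shifts from C4 to C3 as iodobenzene leaves, and the former carbonyl carbon ends as the methyl ester of the trans dihydrobenzofuran A1.
- In favour: the oxidative ring contraction is established on simple flavanones, so in precedent for its own substrate class it is the equal of the chosen plan and arguably better. The aryl shift is stereospecific.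
- Against: two trisubstituted prenyl olefins and a dimethoxyarene compete for the electrophilic iodine. Migration of ring B from C2 to C3 competes with the ring A shift and is favoured by the electron-rich ring B present here. A2 itself needs an oxa-Michael closure next to a di-ortho-substituted aryl group.
- After the key step: A1 is still at the wrong oxidation level and needs ester hydrolysis, decarboxylation and dehydrogenation. It also needs desilylation and cleavage of one of two equivalent methyl ethers beside prenyl groups. Two stereocentres are made only to be destroyed.
- Comparison: structurally it rearranges the heterocycle and leaves the congested ring B to be brought in complete, whereas the chosen plan makes ring B. Mechanistically the prenyl groups are spectators under hydroxide but not under a cationic iodine oxidant. In step economy it is clearly longer.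

Alternative 2: The cut is both aryl–CH2 bonds of the prenyl groups, traced back to the O–C bonds of the bis(1,1-dimethylallyl) ether A4. Heating A4 would effect two aromatic [3,3] shifts through chair transition states with allyl inversion, and tautomerization would give the diprenyl resorcinol A3.
- In favour: both prenyl C–C bonds form in one reagent-free step, no polycarbonyl intermediate is needed, and the 5-arylresorcinol core is easy to reach. On mildness and operational simplicity it is better than the chosen plan.
- Equal: A3 differs from 13 only in the oxygen substituent of ring A, so the endgame (one mono-methylation, one deprotection) is the same.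
- Against: each ether oxygen has two ortho positions. The position between the two oxygens (C4' of the target) is less hindered than those flanked by the benzofuranyl group (C2' and C6'). Nothing in A4 directs the shift to the required positions, and once one group has gone to C4' the 2',6'-pattern is lost. Ortho-prenyl phenols also tend to cyclize to chromans at the temperatures needed.
- Comparison: the chosen plan fixes both prenyl positions constitutionally, because they are carbons of the chain, at the price of a less certain ring closure. Alternative 2 has a safe reaction type but unsecured regiochemistry. Step counts are comparable.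

Alternative 3: The cut is the C7–C7a and C5–C6 bonds of ring A. Photolysis of the furyl diazoketone A6 would cause Wolff rearrangement with furyl shift to a ketene, which would close by 6π electrocyclization onto the vinyl group and tautomerize to the 6-hydroxybenzofuran A5.
- In favour: the regiochemistry of ring A is unambiguous and the conditions are neutral. The C6 phenol emerges free, so ring A needs no protecting group, and on that point it is better than the chosen plan.
- Equal or better after the key step: one operation (mono-demethylation) against two.
- Against: it builds the ring that can be bought and leaves ring B, the hard part, to be made separately and attached to a furan through the same congested biaryl bond. A6 needs a multistep synthesis of a trisubstituted furan with hindered aryl, vinyl and diazoacetyl groups. The ketene can also add to the vinyl group in a [2+2] sense or be trapped, and the carbene can engage the prenyl olefins. A5 carries two equivalent methyl ethers, so one must be cleaved by nucleophilic demethylation beside two prenyl groups.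
- Comparison: structurally it spends its key step on the easy half of the molecule. Mechanistically it is a clean pericyclic cascade with sensitive intermediates. Overall it is longer than the chosen plan.

Key step: step 5

Remark on the chemistry: 11 (C27H32O5) and 13 (C27H30O4) differ by exactly one molecule of water and agree atom for atom, so neither structure needs correction. The closure is classified more precisely as 6-(enolendo)-exo-trig. 11 is racemic and configurationally labile at C2, which is irrelevant because C2 becomes an aromatic carbon. The structure of 11 is kept; its assembly is redesigned around the symmetric diketone 10.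

## Steps

Step 1
Reactants: 1 2,4-dihydroxybenzaldehyde
Product: 2 4-(allyloxy)-2-hydroxybenzaldehyde
Conditions: allyl bromide (1.05 equiv), KHCO3, MeCN, 70 °C
Reagents that add atoms: allyl bromide, C=CCBr
Why: Williamson etherification; the 2-hydroxyl is tied up in a hydrogen bond to the aldehyde and the 4-hydroxyl (para to the formyl group) is the more acidic, so a hydrogencarbonate base should alkylate O4 selectively.

Step 2
Reactants: 2 4-(allyloxy)-2-hydroxybenzaldehyde; 3 ethyl bromoacetate
Product: 6 ethyl 6-(allyloxy)benzofuran-2-carboxylate, via formylphenoxyacetate 4 (not isolated), via 3-hydroxydihydrobenzofuran ester 5 (not isolated)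
Conditions: K2CO3, DMF, 120 °C
Reagents that add atoms: none
Why: O-alkylation of the phenol followed by intramolecular aldol addition of the ester enolate to the ortho aldehyde and dehydration to the aromatic furan (Rap–Stoermer-type benzofuran synthesis); the aldehyde para to the ring oxygen of 1 ends as C3, which places the allyloxy group on C6, and the aryl allyl ether should be stable well below its Claisen temperature.

Step 3
Reactants: 7 pentane-2,4-dione; 8 1-bromo-3-methylbut-2-ene (2.1 equiv in two portions)
Product: 10 2,12-dimethyltrideca-2,11-diene-6,8-dione, via 8-methylnon-7-ene-2,4-dione 9 (not isolated)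
Conditions: LiN(iPr)2 (2.1 equiv), THF, 0 °C; 8 (1.0 equiv); LiN(iPr)2 (1.1 equiv), 0 °C; 8 (1.1 equiv), 0 to 23 °C; aq. NH4Cl
Reagents that add atoms: none
Why: Hauser dianion γ-alkylation run twice in one flask; the 1,3-dianion of 7 should react with the primary allylic bromide only at its terminal carbanion to give the enolate of 9, the next equivalent of amide base removes a proton from the remaining methyl group in preference to the substituted methylene (methyl over methylene kinetic acidity), and the second alkylation gives the symmetric diketone.

Step 4
Reactants: 10 2,12-dimethyltrideca-2,11-diene-6,8-dione (2.2 equiv); 6 ethyl 6-(allyloxy)benzofuran-2-carboxylate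
Product: 11 1-[6-(allyloxy)benzofuran-2-yl]-9-methyl-2-(3-methylbut-2-enyl)dec-8-ene-1,3,5-trione (racemic at C2)
Conditions: 10, LiN(iPr)2 (4.5 equiv), THF, −78 to 0 °C; then 6, −78 to 23 °C; cold aq. NH4Cl; used without prolonged contact with acid or silica
Reagents that add atoms: none
Why: Hauser–Harris aroylation of a 1,3-diketone dianion (a Claisen-type condensation) at its more basic α'-carbon by a non-enolisable aromatic ester; the symmetry of 10 allows only one dianion, the carbon attacked already bears the future C2' prenyl group, and the second equivalent of dianion takes up the acidic proton of 11 so that the valuable ester is consumed while the excess of cheap 10 is recovered.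

Step 5
Reactants: 11 1-[6-(allyloxy)benzofuran-2-yl]-9-methyl-2-(3-methylbut-2-enyl)dec-8-ene-1,3,5-trione
Product: 13 5-[6-(allyloxy)benzofuran-2-yl]-4,6-bis(3-methylbut-2-enyl)benzene-1,3-diol, via cyclic aldol 12 (not isolated)
Conditions: KOH (1 M aq.), 1,4-dioxane, degassed, Ar, 23 to 50 °C; then NaH2PO4 (aq.) to pH 6, 0 °C
Reagents that add atoms: none
Why: Hydroxide removes the most acidic proton, at C4 between the C3 and C5 carbonyls, and because the C2-alkylated C1/C3 diketone is the weaker acid and the poorer enol, C1 should stay largely a free ketone. Proton exchange supplies a small concentration of the C5=C6 enolate, whose carbon C6 adds to the C1 carbonyl in a 6-(enolendo)-exo-trig aldol that forms the C1'–C6' bond and closes ring B as the aldolate of 12. E1cB loss of water and enolization of the resulting cyclohexenedione give the resorcinolate of 13, an aromatic sink that makes the sequence irreversible. The closest known reaction is the alkaline cyclization of heptane-2,4,6-trione to orcinol; here the electrophile is an α-branched aroyl ketone and the nucleophile a methylene, both less reactive than in that case. No stereocentre is created in the product: the three stereocentres of 12 and the one of 11 are all erased on aromatization. The selectivity needed is carbon aldol over oxygen cyclization to the 4-pyranone and over retro-Claisen cleavage at the C1–C2 or C2–C3 bond. The substrate secures the first because C6-to-C1 is the only pairing that gives a six-membered carbocycle and because the pyranone reopens in hydroxide; the second is limited by dilute base, moderate temperature and a non-nucleophilic cosolvent. The allyl ether and the prenyl olefins are inert to hydroxide, and oxygen is excluded because the resorcinolate is easily oxidised.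

Step 6
Reactants: 13 5-[6-(allyloxy)benzofuran-2-yl]-4,6-bis(3-methylbut-2-enyl)benzene-1,3-diol
Product: 14 3-[6-(allyloxy)benzofuran-2-yl]-5-methoxy-2,4-bis(3-methylbut-2-enyl)phenol
Conditions: MeI (0.9 equiv), K2CO3 (1.0 equiv), acetone, 23 °C; recovered 13 recycled
Reagents that add atoms: iodomethane, CI
Why: Williamson O-methylation; the two hydroxyls of 13 are homotopic, so methylation of either gives the same 14, and a slight deficit of MeI should keep the doubly methylated material low while unreacted 13 is returned to the step.

Step 7
Reactants: 14 3-[6-(allyloxy)benzofuran-2-yl]-5-methoxy-2,4-bis(3-methylbut-2-enyl)phenol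
Product: 15 2-[3-hydroxy-5-methoxy-2,6-bis(3-methylbut-2-enyl)phenyl]benzofuran-6-ol
Conditions: Pd(PPh3)4 (5 mol %), morpholine (10 equiv), THF, 23 °C
Reagents that add atoms: none
Why: Tsuji–Trost-type deallylation; zerovalent palladium ionises the aryl allyl ether to a π-allyl complex of divalent palladium and the phenoxide, and morpholine captures the allyl group irreversibly, while the C-bound prenyl groups have no leaving group and the conditions are neutral, so the ortho-prenyl phenols should not cyclize.

## Compound list

1 | 2,4-dihydroxybenzaldehyde | O=Cc1ccc(O)cc1O | starting material
2 | 4-(allyloxy)-2-hydroxybenzaldehyde | O=Cc1ccc(OCC=C)cc1O | intermediate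
3 | ethyl bromoacetate | CCOC(=O)CBr | starting material
4 | ethyl 2-[5-(allyloxy)-2-formylphenoxy]acetate | CCOC(=O)COc1cc(OCC=C)ccc1C=O | intermediate (not isolated)
5 | ethyl 6-(allyloxy)-3-hydroxy-2,3-dihydrobenzofuran-2-carboxylate (racemic mixture of cis and trans isomers) | CCOC(=O)C1Oc2cc(OCC=C)ccc2C1O | intermediate (not isolated)
6 | ethyl 6-(allyloxy)benzofuran-2-carboxylate | CCOC(=O)c1cc2ccc(OCC=C)cc2o1 | intermediate
7 | pentane-2,4-dione | CC(=O)CC(=O)C | starting material
8 | 1-bromo-3-methylbut-2-ene | CC(C)=CCBr | starting material
9 | 8-methylnon-7-ene-2,4-dione (formed as its lithium enolate) | CC(=O)CC(=O)CCC=C(C)C | intermediate (not isolated)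
10 | 2,12-dimethyltrideca-2,11-diene-6,8-dione | CC(C)=CCCC(=O)CC(=O)CCC=C(C)C | intermediate
11 | 1-[6-(allyloxy)benzofuran-2-yl]-9-methyl-2-(3-methylbut-2-enyl)dec-8-ene-1,3,5-trione (racemic, labile at C2) | C=CCOc1ccc2cc(C(=O)C(CC=C(C)C)C(=O)CC(=O)CCC=C(C)C)oc2c1 | intermediate
12 | 5-[6-(allyloxy)benzofuran-2-yl]-5-hydroxy-4,6-bis(3-methylbut-2-enyl)cyclohexane-1,3-dione (racemic mixture of diastereomers) | C=CCOc1ccc2cc(C3(O)C(CC=C(C)C)C(=O)CC(=O)C3CC=C(C)C)oc2c1 | intermediate (not isolated)
13 | 5-[6-(allyloxy)benzofuran-2-yl]-4,6-bis(3-methylbut-2-enyl)benzene-1,3-diol | C=CCOc1ccc2cc(-c3c(CC=C(C)C)c(O)cc(O)c3CC=C(C)C)oc2c1 | intermediate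
14 | 3-[6-(allyloxy)benzofuran-2-yl]-5-methoxy-2,4-bis(3-methylbut-2-enyl)phenol | C=CCOc1ccc2cc(-c3c(CC=C(C)C)c(O)cc(OC)c3CC=C(C)C)oc2c1 | intermediate
15 | 2-[3-hydroxy-5-methoxy-2,6-bis(3-methylbut-2-enyl)phenyl]benzofuran-6-ol | COc1cc(O)c(CC=C(C)C)c(-c2cc3ccc(O)cc3o2)c1CC=C(C)C | target

## Step count and risks

Total: 7 steps. Longest linear sequence: 6 steps (steps 1, 2, 4, 5, 6, 7 from 1); step 3 is a one-step side branch.

Step 5 (key step). Most likely failure: retro-Claisen cleavage by hydroxide at the non-enolised C1 or C3 carbonyl of the α-branched diketone unit outruns the slow carbon aldol onto the hindered aroyl ketone, which the 6-alkoxy group further deactivates by donation through the benzofuran. A second failure is closure on oxygen to the 4-pyranone during acidification.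
Fallback: defer both prenyl groups so that the ring closure becomes the classical unbranched case; it sets out from 6 and 7 and comes back at 13.
- The dianion of 7 (LiN(iPr)2, THF) is aroylated with 6 to give 1-[6-(allyloxy)benzofuran-2-yl]hexane-1,3,5-trione F1, which has an unbranched aroyl terminus and a methyl ketone as nucleophile.
- Aqueous KOH should close F1 to 5-[6-(allyloxy)benzofuran-2-yl]benzene-1,3-diol F2.
- Both phenols are etherified with 3-chloro-3-methylbut-1-yne (DBU, CuCl2 cat., MeCN) to 6-(allyloxy)-2-[3,5-bis(2-methylbut-3-yn-2-yloxy)phenyl]benzofuran F3.
- Semihydrogenation (H2, Pd on CaCO3 poisoned with Pb(OAc)2, quinoline) gives 6-(allyloxy)-2-[3,5-bis(2-methylbut-3-en-2-yloxy)phenyl]benzofuran F4.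
- Heating at about 120 °C in N,N-diethylaniline should rearrange the two tertiary allyl ethers by aromatic Claisen shift, while the primary allyl ether, which needs a much higher temperature, should stay, giving 13.
- The weak point of this detour is regiochemistry: migration to the carbon between the two oxygens competes with migration to the carbons next to the benzofuranyl group.

Step 4. Most likely failure: incomplete formation or sluggish C-acylation of the secondary dianion carbon, so that proton transfer returns both partners, or a second aroylation of the product anion.
Fallback: build the chain in the other direction with a primary carbanion; it sets out from 6 and comes back at 11.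
- Claisen condensation of 6 with acetone (NaH, THF) gives 1-[6-(allyloxy)benzofuran-2-yl]butane-1,3-dione F5.
- C-prenylation with 8 (K2CO3, acetone) gives 1-[6-(allyloxy)benzofuran-2-yl]-2-(3-methylbut-2-enyl)butane-1,3-dione F6.
- The dianion of F6 (LiN(iPr)2, THF) is acylated at its terminal methyl carbon with N-methoxy-N,5-dimethylhex-4-enamide F7, made from purchased 5-methylhex-4-enoic acid with carbonyldiimidazole and N,O-dimethylhydroxylamine hydrochloride, to give 11.

Step 6. Most likely failure: the second methylation runs at nearly the same rate as the first, so conversion per pass stays low, and some methylation on carbon at the position between the two oxygens is possible.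
Fallback: replace statistical mono-protection by exhaustive methylation and selective mono-demethylation; it sets out from 13 and comes back at 15, bypassing 14 and step 7.
- Excess MeI and K2CO3 convert 13 into 6-(allyloxy)-2-[3,5-dimethoxy-2,6-bis(3-methylbut-2-enyl)phenyl]benzofuran F8.
- NaSEt in DMF at 120 to 140 °C should cleave the allyl ether and one methyl ether by SN2 attack of thiolate. The phenoxide formed on ring B deactivates the second methyl ether, so the reaction should stop at 15.

Step 3. Most likely failure: the second deprotonation occurs partly at the substituted methylene of 9, giving a branched isomer, together with over-alkylation.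
Fallback: make the second arm by acylation instead of alkylation; it sets out from 7 and 8 and comes back at 10.
- Alkylation of 7 with 8 under K2CO3 in refluxing ethanol, with cleavage of one acetyl group in the same pot, gives 6-methylhept-5-en-2-one F9 (which can also be bought).
- The kinetic lithium enolate of F9 (LiN(iPr)2, THF, −78 °C, two equivalents) is acylated with ethyl 5-methylhex-4-enoate F10 to give 10. F10 is obtained by Johnson–Claisen rearrangement of purchased 2-methylbut-3-en-2-ol with triethyl orthoacetate.

## Further compounds

F1 | step 5 | 1-[6-(allyloxy)benzofuran-2-yl]hexane-1,3,5-trione | CC(=O)CC(=O)CC(=O)c1cc2ccc(OCC=C)cc2o1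
F2 | step 5 | 5-[6-(allyloxy)benzofuran-2-yl]benzene-1,3-diol | Oc1cc(O)cc(-c2cc3ccc(OCC=C)cc3o2)c1
F3 | step 5 | 6-(allyloxy)-2-[3,5-bis(2-methylbut-3-yn-2-yloxy)phenyl]benzofuran | C#CC(C)(C)Oc1cc(OC(C)(C)C#C)cc(-c2cc3ccc(OCC=C)cc3o2)c1
F4 | step 5 | 6-(allyloxy)-2-[3,5-bis(2-methylbut-3-en-2-yloxy)phenyl]benzofuran | C=CC(C)(C)Oc1cc(OC(C)(C)C=C)cc(-c2cc3ccc(OCC=C)cc3o2)c1
F5 | step 4 | 1-[6-(allyloxy)benzofuran-2-yl]butane-1,3-dione | CC(=O)CC(=O)c1cc2ccc(OCC=C)cc2o1
F6 | step 4 | 1-[6-(allyloxy)benzofuran-2-yl]-2-(3-methylbut-2-enyl)butane-1,3-dione (racemic) | CC(=O)C(CC=C(C)C)C(=O)c1cc2ccc(OCC=C)cc2o1
F7 | step 4 | N-methoxy-N,5-dimethylhex-4-enamide | CON(C)C(=O)CCC=C(C)C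
F8 | step 6 | 6-(allyloxy)-2-[3,5-dimethoxy-2,6-bis(3-methylbut-2-enyl)phenyl]benzofuran | C=CCOc1ccc2cc(-c3c(CC=C(C)C)c(OC)cc(OC)c3CC=C(C)C)oc2c1
F9 | step 3 | 6-methylhept-5-en-2-one | CC(=O)CCC=C(C)C
F10 | step 3 | ethyl 5-methylhex-4-enoate | CCOC(=O)CCC=C(C)C
A1 | alternative 1 | methyl trans-2-[3,5-dimethoxy-2,6-bis(3-methylbut-2-enyl)phenyl]-6-(triisopropylsilyloxy)-2,3-dihydrobenzofuran-3-carboxylate (racemic, one enantiomer drawn) | COC(=O)[C@H]1[C@H](c2c(CC=C(C)C)c(OC)cc(OC)c2CC=C(C)C)Oc2cc(O[Si](C(C)C)(C(C)C)C(C)C)ccc21
A2 | alternative 1 | 2-[3,5-dimethoxy-2,6-bis(3-methylbut-2-enyl)phenyl]-7-(triisopropylsilyloxy)chroman-4-one (racemic) | O=C1CC(c2c(CC=C(C)C)c(OC)cc(OC)c2CC=C(C)C)Oc2cc(O[Si](C(C)C)(C(C)C)C(C)C)ccc21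
A3 | alternative 2 | 5-[6-(triisopropylsilyloxy)benzofuran-2-yl]-4,6-bis(3-methylbut-2-enyl)benzene-1,3-diol | CC(C)=CCc1c(O)cc(O)c(CC=C(C)C)c1-c1cc2ccc(O[Si](C(C)C)(C(C)C)C(C)C)cc2o1
A4 | alternative 2 | 2-[3,5-bis(2-methylbut-3-en-2-yloxy)phenyl]-6-(triisopropylsilyloxy)benzofuran | C=CC(C)(C)Oc1cc(OC(C)(C)C=C)cc(-c2cc3ccc(O[Si](C(C)C)(C(C)C)C(C)C)cc3o2)c1
A5 | alternative 3 | 2-[3,5-dimethoxy-2,6-bis(3-methylbut-2-enyl)phenyl]benzofuran-6-ol | COc1cc(OC)c(CC=C(C)C)c(-c2cc3ccc(O)cc3o2)c1CC=C(C)C
A6 | alternative 3 | 2-diazo-1-{5-[3,5-dimethoxy-2,6-bis(3-methylbut-2-enyl)phenyl]-3-vinylfuran-2-yl}ethanone | [N-]=[N+]=CC(=O)c1oc(-c2c(CC=C(C)C)c(OC)cc(OC)c2CC=C(C)C)cc1C=C
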